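A small charge of free catalyst, 5 mol% on the substrate or 0.250 mM, had to catch a coupling partner that also decays by itself.

    catalyst intermediate B → free catalyst + target (k1 = 8.34 s⁻¹, Ea1 = 56.0 kJ mol⁻¹)
    coupling partner → decomposed reagent (k2 = 0.0476 s⁻¹, Ea2 = 84.0 kJ mol⁻¹)
    substrate + free catalyst → catalyst intermediate A (k3 = 779 M⁻¹ s⁻¹, Ea3 = 36.0 kJ mol⁻¹)
    coupling partner + catalyst intermediate A → catalyst intermediate B (k4 = 151 M⁻¹ s⁻¹, Ea4 = 47.0 kJ mol⁻¹)
    (constants at 20 °C)

in all of them: substrate 5.0 mM; coupling partner 0.800 equiv; free catalyst 5 mol%; time 30 s

|  | temperature |
|---|---|
| violet | 20 °C |
| blue | 80 °C |
| red | 50 °C |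

- at 20 °C the constants are as listed, elsewhere as the activation energies make them

- the best flask by amount of target, in percent of the substrate charged; "all alike" if 1.5 percentage points covers them all (violet / blue / red / all alike)
- amount of target at the end, in percent of the substrate charged, violet
- amount of target at the end, in percent of the substrate charged, blue
- amount of target at the end, in percent of the substrate charged, red

First I asked where the catalyst waited. At the start of violet, binding of substrate ran at 3.90 s⁻¹ per catalyst and release of target at 8.34 s⁻¹, while capture of coupling partner ran at 0.604 s⁻¹. Capture was slower than both, and it slowed further as the partner fell. So I took catalyst intermediate A as the resting state, with c(catalyst intermediate A) near 0.250 mM.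

Next I asked what became of the partner, the limiting reagent at 0.800 equiv. In violet it had two exits: capture at 0.0377 s⁻¹ and decay at 0.0476 s⁻¹. The capture share, capture over capture plus decay, was 44.2%. Each captured partner gives one target, so the ceiling for violet was 35.4% of the substrate charged.

Then I asked whether violet had the time. The partner's lifetime was 11.7 s, so I reckoned 7.73% of it remaining after 30 s. I reckoned 32.7% for violet.

Last I asked whether heat helped. From violet to blue, decay speeds up by a factor of 350 and capture by 26, so decay gains more than capture. The share in blue fell to 5.67%, a ceiling of 4.54%. I reckoned the loading of the catalyst in blue at 0.0209 s, against a partner lifetime of 0.0568 s, so I put blue under that ceiling. Violet's ceiling stood above blue's, and I put red, heated less than blue, between them.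

The forecast named violet, with 29.8% for violet, 3.1% for blue and 10.9% for red, on this ground: “Decomposition has the highest Ea, so heating favours it.”

The simulation gave 29.7% in violet, 3.04% in blue and 10.9% in red, so violet was ahead of both. Violet's result lay 3 percentage points below my reckoning, and at 15.0 s catalyst intermediate A in violet stood at 91.9% of the catalyst, not the whole I had taken. Violet's target reached 32.7% after 300 s, under the 35.4% that the share 44.2% allows. Blue stayed under its 4.54%. A neighbour of blue with 1.2 mol% of free catalyst reckons the same way: capture at 0.240 s⁻¹ against decay at 16.6 s⁻¹ gives a ceiling of 1.14%. That flask gave 0.763%, which is 0.669 of its ceiling, against 0.670 in blue.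

(The rate constants come from no measurement; no experiment stands behind them.)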